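**Plan**

- Lactone numbering: O1, C2 (carbonyl), C3 (methyl), C4 (carboxyl), C5 (H and chain); chain carbons C1' (on C5) to C15'.
- Retrosynthesis cuts, in order: the tert-butyl ester on the C4 carboxyl; the C5–C1' bond, giving a racemic 5-bromobutenolide and pentadec-14-en-2-one; C5–Br back to C5–H2; the ring at C3=C4 and O1–C5; the chain at C11'–C12'.
- Forward: a one-pot O-alkylation and intramolecular Horner–Wadsworth–Emmons reaction builds the furan-2(5H)-one ring; NBS brominates C5; a copper-catalysed 1,4-addition makes the alkenyl methyl ketone; a nickel-catalysed enantioconvergent hydroalkylation joins the halves at C5–C1'; TFA frees the acid.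
- Enabling feature: C5 of the furan-2(5H)-one ring is α to O1 and allylic to C3=C4, which is conjugated to C2=O and to the C4 ester. C5–H is therefore the weakest C–H bond, C5–Br gives the same planar radical from either enantiomer, and the C4 ester carbonyl sits next to C5 where it can bind nickel.
- Stereochemistry: the only stereocentre, C5 (R), is set in the coupling by a chiral bis(oxazoline)nickel catalyst; the bromide is used as the racemate.

Key step: step 4

Assumption: the sense of induction at C5 for this new electrophile cannot be read from acyclic precedent, so (S,S)-Ph-BOX [(4S,4'S)-2,2'-(propane-2,2-diyl)bis(4-phenyl-4,5-dihydrooxazole)] in step 4 stands for whichever antipode a pilot run shows to give the (R) lactone.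

**Step 1**
Reactants: 1 tert-butyl 3-bromo-2-oxopropanoate (tert-butyl bromopyruvate); 2 2-(diethoxyphosphoryl)propanoic acid
Product: 4 tert-butyl 4-methyl-5-oxo-2,5-dihydrofuran-3-carboxylate, via keto phosphonate ester 3 (not isolated)
Conditions: KHCO3, DMF, 0 °C to rt; then LiCl, DBU, 0 °C to rt
Reagents that add atoms: none
Why: The carboxylate of 2 should displace the bromide of the α-bromo ketone to give 3, whose phosphonate carbanion then attacks the very electrophilic α-keto ester carbonyl (5-exo-trig) in an intramolecular Horner–Wadsworth–Emmons olefination under Masamune–Roush conditions, the standard butenolide annulation; no stereocentre is formed.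

**Step 2**
Reactants: 4 tert-butyl 4-methyl-5-oxo-2,5-dihydrofuran-3-carboxylate
Product: 5 rac-tert-butyl 2-bromo-4-methyl-5-oxo-2,5-dihydrofuran-3-carboxylate
Conditions: NBS (1.05 equiv), AIBN (cat.), PhCF3, 85 °C
Reagents that add atoms: N-bromosuccinimide, O=C1CCC(=O)N1Br
Why: Wohl–Ziegler bromination should take the ring CH2 (lactone C5) because its radical is α to the ring oxygen and allylic to C3=C4, as in the known C5 bromination of 3-methylfuran-2(5H)-one; the new stereocentre is formed as a racemate on purpose because the next step is enantioconvergent.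

**Step 3**
Reactants: 6 11-bromoundec-1-ene; 7 but-3-en-2-one (methyl vinyl ketone)
Product: 10 pentadec-14-en-2-one, via undec-10-enylmagnesium bromide 8 (not isolated), via silyl enol ether 9 (not isolated)
Conditions: Mg, THF, rt; then CuBr·SMe2 (5 mol %), TMSCl, 7, THF, −78 °C; then 1 M HCl
Reagents that add atoms: magnesium, [Mg]; chlorotrimethylsilane, C[Si](C)(C)Cl (their atoms stay in 8 and 9 only)
Why: Copper-catalysed 1,4-addition of a primary alkyl Grignard reagent to an enone, accelerated by TMSCl, which traps the enolate as 9 and so suppresses 1,2-addition and polymerisation, should give the methyl ketone after acid work-up with the terminal alkene untouched.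

**Step 4**
Reactants: 5 rac-tert-butyl 2-bromo-4-methyl-5-oxo-2,5-dihydrofuran-3-carboxylate; 10 pentadec-14-en-2-one
Product: 11 tert-butyl (2R)-4-methyl-5-oxo-2-(14-oxopentadecyl)-2,5-dihydrofuran-3-carboxylate
Conditions: NiBr2·DME (10 mol %), (S,S)-Ph-BOX (12 mol %), (EtO)3SiH (2 equiv), K3PO4·H2O (2 equiv), Et2O/DMA, rt
Reagents that add atoms: none
Why: Proposed new method: a nickel hydride made from the nickel bromide, (EtO)3SiH and phosphate should add anti-Markovnikov to the terminal alkene of 10 to give a primary alkylnickel, while monovalent nickel abstracts bromine from either enantiomer of 5 to give one and the same planar C5 radical (α to O1 and allylic to C3=C4), which the chiral divalent alkylnickel captures before C(sp3)–C(sp3) reductive elimination from trivalent nickel forms the C5–C1' bond. The closest known reaction type is the nickel/bis(oxazoline)-catalysed enantioconvergent coupling of racemic acyclic 1-bromoalkyl esters with terminal olefins and a hydrosilane, together with the nickel-catalysed enantioconvergent Negishi coupling of racemic secondary allylic chlorides; a cyclic bromolactone that is both at once has not been used. No ring is closed. The C5 stereocentre is set by the C2-symmetric ligand on nickel in the radical capture and reductive elimination, independently of the configuration of the bromide, and the carbonyl oxygen of the C4 ester can bind nickel in a five-membered chelate (Ni–C5–C4–C=O) that takes the role of the acyloxy carbonyl of the acyclic substrates in fixing the flat ring in the chiral pocket. The step needs coupling at C5 and not at C3 of the delocalised radical, which the fully substituted C3 and the loss of conjugation to both carbonyl groups on C3 attack secure; linear alkyl transfer, which the unactivated terminal alkene secures; and a nickel hydride that ignores the remote methyl ketone and the tetrasubstituted, electron-poor ring alkene.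

**Step 5**
Reactants: 11 tert-butyl (2R)-4-methyl-5-oxo-2-(14-oxopentadecyl)-2,5-dihydrofuran-3-carboxylate
Product: 12 isomuronic acid, (2R)-4-methyl-5-oxo-2-(14-oxopentadecyl)-2,5-dihydrofuran-3-carboxylic acid
Conditions: TFA/CH2Cl2 (1:4), 0 °C to rt
Reagents that add atoms: none
Why: Acidolysis of the tert-butyl ester with loss of isobutene should leave the lactone, the ketone and the C5 stereocentre untouched, whereas basic hydrolysis would risk deprotonation at C5.

**Compound list**

1 | tert-butyl 3-bromo-2-oxopropanoate | BrCC(=O)C(=O)OC(C)(C)C | starting material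
2 | 2-(diethoxyphosphoryl)propanoic acid | CCOP(=O)(OCC)C(C)C(O)=O | starting material
3 | tert-butyl 3-{[2-(diethoxyphosphoryl)propanoyl]oxy}-2-oxopropanoate | CCOP(=O)(OCC)C(C)C(=O)OCC(=O)C(=O)OC(C)(C)C | intermediate
4 | tert-butyl 4-methyl-5-oxo-2,5-dihydrofuran-3-carboxylate | CC1=C(C(=O)OC(C)(C)C)COC1=O | intermediate
5 | rac-tert-butyl 2-bromo-4-methyl-5-oxo-2,5-dihydrofuran-3-carboxylate | CC1=C(C(=O)OC(C)(C)C)C(Br)OC1=O | intermediate
6 | 11-bromoundec-1-ene | C=CCCCCCCCCCBr | starting material
7 | but-3-en-2-one | CC(=O)C=C | starting material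
8 | undec-10-enylmagnesium bromide | C=CCCCCCCCCC[Mg]Br | intermediate
9 | trimethyl(pentadeca-2,14-dien-2-yloxy)silane | CC(O[Si](C)(C)C)=CCCCCCCCCCCC=C | intermediate
10 | pentadec-14-en-2-one | CC(=O)CCCCCCCCCCCC=C | intermediate
11 | tert-butyl (2R)-4-methyl-5-oxo-2-(14-oxopentadecyl)-2,5-dihydrofuran-3-carboxylate | CC(=O)CCCCCCCCCCCCC[C@H]1OC(=O)C(C)=C1C(=O)OC(C)(C)C | intermediate
12 | isomuronic acid, (2R)-4-methyl-5-oxo-2-(14-oxopentadecyl)-2,5-dihydrofuran-3-carboxylic acid | CC(=O)CCCCCCCCCCCCC[C@H]1OC(=O)C(C)=C1C(=O)O | target

**Step count**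

Total: 5 steps. Longest linear sequence: 4 steps (steps 1, 2, 4, 5).

**Steps most likely to fail**

Step 4 (labelled new method).
- What may go wrong: poor enantioselection if the flat ring does not bind nickel through the C4 ester; reduction of the C–Br bond by the nickel hydride; dimerisation of the C5 radical; hydrolysis of the bromolactone by the hydrated base; slow racemisation of the product by deprotonation at C5.
- Fallback (sets out from 5 and 10, comes back at 12), using the established titanium/bis(sulfonamide)-catalysed addition of functionalised dialkylzincs to unsaturated aldehydes: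
  - Hydrolysis of 5 (NaHCO3, aqueous acetone) should give tert-butyl 2-hydroxy-4-methyl-5-oxo-2,5-dihydrofuran-3-carboxylate F1. Its ring-opened carboxylate is methylated (MeI, K2CO3, DMF) to 1-tert-butyl 4-methyl (2E)-2-formyl-3-methylbut-2-enedioate F2.
  - Ketone 10 is protected (ethylene glycol, TsOH, benzene, reflux) as 2-methyl-2-(tridec-12-en-1-yl)-1,3-dioxolane F3. Hydroboration (Et2BH) gives diethyl[13-(2-methyl-1,3-dioxolan-2-yl)tridecyl]borane F4, and boron–zinc exchange (Et2Zn, then evacuation) gives bis[13-(2-methyl-1,3-dioxolan-2-yl)tridecyl]zinc F5.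
  - Addition of F5 to F2 with Ti(OiPr)4 and (1S,2S)-1,2-bis(trifluoromethanesulfonamido)cyclohexane (toluene, −20 °C) should give 1-tert-butyl 4-methyl (2E)-2-[(1R)-1-hydroxy-14-(2-methyl-1,3-dioxolan-2-yl)tetradecyl]-3-methylbut-2-enedioate F6. The (R) sense is expected by analogy with simple aldehydes, where this ligand antipode delivers the alkyl group to the face that places O, the sp2 carbon and the alkyl group in this order.
  - F6 closes onto the cis methyl ester (CSA cat., CH2Cl2) to tert-butyl (2R)-4-methyl-2-[13-(2-methyl-1,3-dioxolan-2-yl)tridecyl]-5-oxo-2,5-dihydrofuran-3-carboxylate F7.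
  - TFA/CH2Cl2/H2O then removes the dioxolane and the tert-butyl ester together to give 12.

Step 2.
- What may go wrong: hydrogen abstraction from the C3 methyl group (vinylogous to the C4 ester) competing with C5; a second bromination at C5; loss of the tert-butyl ester through HBr.
- Fallback (sets out from 4, comes back at 5): an ionic route in place of the radical one. Silylation of 4 (TBSOTf, Et3N, CH2Cl2, 0 °C) should give tert-butyl 5-[(tert-butyldimethylsilyl)oxy]-4-methylfuran-3-carboxylate F8. Electrophilic bromination of this silyloxyfuran (NBS, CH2Cl2, −78 °C) can only occur at the free ring position that becomes lactone C5, the known route from 2-silyloxyfurans to 5-halofuran-2(5H)-ones, and gives 5.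

Step 1.
- What may go wrong: enolisation of the acyloxymethyl ketone toward its CH2 group, with acyl migration, outrunning carbanion attack; base-induced self-condensation of the bromopyruvate.
- Fallback (sets out from 1, comes back at 4): C–C bond formation without base. O-alkylation of 2-bromopropanoic acid by 1 (KHCO3, DMF, 0 °C) should give tert-butyl 3-[(2-bromopropanoyl)oxy]-2-oxopropanoate F9. An intramolecular Reformatsky reaction (activated Zn, THF) closes it to tert-butyl 3-hydroxy-4-methyl-5-oxooxolane-3-carboxylate F10, and dehydration (MsCl, Et3N, then DBU) toward the lactone carbonyl gives 4.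

**Further compounds**

F1 | step 4 | tert-butyl 2-hydroxy-4-methyl-5-oxo-2,5-dihydrofuran-3-carboxylate | CC1=C(C(=O)OC(C)(C)C)C(O)OC1=O
F2 | step 4 | 1-tert-butyl 4-methyl (2E)-2-formyl-3-methylbut-2-enedioate | COC(=O)/C(C)=C(C=O)/C(=O)OC(C)(C)C
F3 | step 4 | 2-methyl-2-(tridec-12-en-1-yl)-1,3-dioxolane | C=CCCCCCCCCCCCC1(C)OCCO1
F4 | step 4 | diethyl[13-(2-methyl-1,3-dioxolan-2-yl)tridecyl]borane | CCB(CC)CCCCCCCCCCCCCC1(C)OCCO1
F5 | step 4 | bis[13-(2-methyl-1,3-dioxolan-2-yl)tridecyl]zinc | CC1(CCCCCCCCCCCCC[Zn]CCCCCCCCCCCCCC2(C)OCCO2)OCCO1
F6 | step 4 | 1-tert-butyl 4-methyl (2E)-2-[(1R)-1-hydroxy-14-(2-methyl-1,3-dioxolan-2-yl)tetradecyl]-3-methylbut-2-enedioate | COC(=O)/C(C)=C([C@H](O)CCCCCCCCCCCCCC1(C)OCCO1)/C(=O)OC(C)(C)C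
F7 | step 4 | tert-butyl (2R)-4-methyl-2-[13-(2-methyl-1,3-dioxolan-2-yl)tridecyl]-5-oxo-2,5-dihydrofuran-3-carboxylate | CC1(CCCCCCCCCCCCC[C@H]2OC(=O)C(C)=C2C(=O)OC(C)(C)C)OCCO1
F8 | step 2 | tert-butyl 5-[(tert-butyldimethylsilyl)oxy]-4-methylfuran-3-carboxylate | Cc1c(O[Si](C)(C)C(C)(C)C)occ1C(=O)OC(C)(C)C
F9 | step 1 | tert-butyl 3-[(2-bromopropanoyl)oxy]-2-oxopropanoate | CC(Br)C(=O)OCC(=O)C(=O)OC(C)(C)C
F10 | step 1 | tert-butyl 3-hydroxy-4-methyl-5-oxooxolane-3-carboxylate | CC1C(=O)OCC1(O)C(=O)OC(C)(C)C
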